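## Retrosynthetic overview

1. Target 21 ⇐ O‑benzyl, bis‑O‑TBS ketone 19 ⇐ (1S,2S)‑1‑aryl‑2‑aryloxy‑propane‑1,3‑diol 17. The benzylic carbinol is oxidised late, so only C2 has to be controlled.
2. Diol 17 ⇐ Evans syn‑aldol adduct 16. The key C–C bond (ArC–C2) joins aldehyde 13 and the boron enolate of N‑(aryloxyacetyl)oxazolidinone 11.
3. Imide 11 ⇐ aryloxyacetic acid 8 ⇐ eugenol 1 + ethyl bromoacetate 2 (allyl → 3‑hydroxypropyl by hydroboration). Aldehyde 13 ⇐ syringaldehyde 12.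
4. No ring is formed: both benzene rings are bought, and the oxazolidinone ring belongs to the auxiliary, which is cleaved off and recovered.

Assumption: the SMILES descriptor corresponds to (S) at C2, and (R)‑4‑benzyl‑1,3‑oxazolidin‑2‑one is taken as a purchasable auxiliary. TBS = tert‑butyldimethylsilyl.

## Route

Step 1
Reactants: 1 eugenol; 2 ethyl bromoacetate
Product: 3 ethyl 2-(4-allyl-2-methoxyphenoxy)acetate
Conditions: K2CO3 (1.5 equiv), acetone, reflux
Reagents that add atoms: none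
Why: Williamson ether synthesis; the phenoxide displaces the activated primary bromide cleanly by SN2.

Step 2
Reactants: 3 ethyl 2-(4-allyl-2-methoxyphenoxy)acetate
Product: 5 ethyl 2-[4-(3-hydroxypropyl)-2-methoxyphenoxy]acetate, via alkylborane 4 (not isolated)
Conditions: 9-BBN (1.2 equiv), THF, 0 °C to rt; then aq. NaOAc, 30% H2O2, 0 °C to rt
Reagents that add atoms: 9-BBN, [H]B1C2CCCC1CCC2 (its boron stays in 4 only); hydrogen peroxide, OO (the O of the new OH)
Why: Anti‑Markovnikov hydroboration–oxidation; 9-BBN adds to the terminal alkene much faster than it reduces an ester, and the acetate‑buffered peroxide work-up spares the ester.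

Step 3
Reactants: 5 ethyl 2-[4-(3-hydroxypropyl)-2-methoxyphenoxy]acetate
Product: 6 ethyl 2-[4-(3-(TBSO)propyl)-2-methoxyphenoxy]acetate
Conditions: TBSCl (1.2 equiv), imidazole (2.5 equiv), DMF, 0 °C to rt
Reagents that add atoms: TBSCl, CC(C)(C)[Si](C)(C)Cl
Why: Standard silylation of a primary alcohol; the TBS ether survives every step up to the fluoride deprotection.

Step 4
Reactants: 6 ethyl 2-[4-(3-(TBSO)propyl)-2-methoxyphenoxy]acetate
Product: 8 2-[4-(3-(TBSO)propyl)-2-methoxyphenoxy]acetic acid, via lithium carboxylate 7 (not isolated)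
Conditions: LiOH·H2O (1.5 equiv), THF/H2O 3:1, 0 °C to rt; then cold 0.5 M HCl to pH 4
Reagents that add atoms: LiOH, [Li+].[OH-] (Li in 7; its O becomes the acid OH)
Why: Saponification of an activated aryloxyacetate is fast, and a primary TBS ether is stable to aqueous LiOH and to brief cold acidification.

Step 5
Reactants: 8 2-[4-(3-(TBSO)propyl)-2-methoxyphenoxy]acetic acid; 9 (R)-4-benzyl-1,3-oxazolidin-2-one
Product: 11 (R)-4-benzyl-3-{2-[4-(3-(TBSO)propyl)-2-methoxyphenoxy]acetyl}-1,3-oxazolidin-2-one, via mixed pivalic anhydride 10 (not isolated)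
Conditions: PivCl (1.1 equiv), Et3N (2.5 equiv), THF, −20 to 0 °C; then LiCl (1.1 equiv), 9, rt
Reagents that add atoms: pivaloyl chloride, CC(C)(C)C(Cl)=O (its acyl group is in 10 only)
Why: One‑pot mixed‑anhydride N‑acylation; the LiCl‑activated oxazolidinone attacks the unhindered aryloxyacetyl carbonyl, not the tert‑butyl‑shielded one.

Step 6
Reactants: 12 syringaldehyde
Product: 13 4-(benzyloxy)-3,5-dimethoxybenzaldehyde
Conditions: BnBr (1.2 equiv), K2CO3 (2 equiv), DMF, 60 °C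
Reagents that add atoms: benzyl bromide, BrCc1ccccc1
Why: Williamson O‑benzylation masks the acidic phenol, which would otherwise quench the boron enolate.

Step 7
Reactants: 11 (R)-4-benzyl-3-{2-[4-(3-(TBSO)propyl)-2-methoxyphenoxy]acetyl}-1,3-oxazolidin-2-one; 13 4-(benzyloxy)-3,5-dimethoxybenzaldehyde
Product: 16 (R)-4-benzyl-3-[(2R,3S)-3-[4-(benzyloxy)-3,5-dimethoxyphenyl]-3-hydroxy-2-[4-(3-(TBSO)propyl)-2-methoxyphenoxy]propanoyl]-1,3-oxazolidin-2-one, via boron enolate 14 (not isolated), via boron aldolate 15 (not isolated)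
Conditions: Bu2BOTf (1.3 equiv), iPr2NEt (1.5 equiv), CH2Cl2, 0 °C; 13 (1.2 equiv), −78 to 0 °C; then pH 7 phosphate buffer, MeOH, 30% H2O2, 0 °C
Reagents that add atoms: Bu2BOTf, CCCCB(CCCC)OS(=O)(=O)C(F)(F)F (its Bu2B group is in 14 and 15 only)
Why: Evans syn‑aldol reaction; the (Z)‑boron enolate reacts through a dipole‑minimised Zimmerman–Traxler chair in which the (R)‑benzyl group blocks one enolate face, setting C2 as R and C3 as S, with minor diastereomers removed by chromatography.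

Step 8
Reactants: 16 the syn‑aldol adduct
Product: 17 (1S,2S)-1-[4-(benzyloxy)-3,5-dimethoxyphenyl]-2-[4-(3-(TBSO)propyl)-2-methoxyphenoxy]propane-1,3-diol
Conditions: NaBH4 (4 equiv), THF/H2O 4:1, 0 °C to rt; auxiliary 9 recovered by chromatography
Reagents that add atoms: none
Why: Chemoselective borohydride reduction of the exocyclic imide carbonyl releases the primary alcohol without touching C2; the C2 descriptor changes from R to S only because the CIP priorities change.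

Step 9
Reactants: 17 the 1,3‑diol
Product: 18 (1S,2S)-1-[4-(benzyloxy)-3,5-dimethoxyphenyl]-3-(TBSO)-2-[4-(3-(TBSO)propyl)-2-methoxyphenoxy]propan-1-ol
Conditions: TBSCl (1.1 equiv), imidazole (2.2 equiv), CH2Cl2, 0 °C
Reagents that add atoms: TBSCl, CC(C)(C)[Si](C)(C)Cl
Why: Selective silylation; the primary hydroxyl reacts far faster than the hindered secondary benzylic one.

Step 10
Reactants: 18 the secondary benzylic alcohol
Product: 19 (S)-1-[4-(benzyloxy)-3,5-dimethoxyphenyl]-3-(TBSO)-2-[4-(3-(TBSO)propyl)-2-methoxyphenoxy]propan-1-one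
Conditions: Dess–Martin periodinane (1.3 equiv), CH2Cl2, 0 °C to rt; cold Na2S2O3/NaHCO3 wash
Reagents that add atoms: none
Why: Dess–Martin oxidation proceeds without base, so the now enolisable C2 centre is not epimerised while the sacrificial carbinol centre is removed.

Step 11
Reactants: 19 the bis‑TBS ketone
Product: 20 (S)-1-[4-(benzyloxy)-3,5-dimethoxyphenyl]-3-hydroxy-2-[4-(3-hydroxypropyl)-2-methoxyphenoxy]propan-1-one
Conditions: HF·pyridine, pyridine, THF, 0 °C to rt; pH 7 buffer work-up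
Reagents that add atoms: none
Why: Buffered HF desilylation of both primary silyl ethers avoids basic fluoride, which could cause retro‑aldol loss of formaldehyde, β‑elimination or epimerisation at C2.

Step 12
Reactants: 20 the O‑benzyl ketone
Product: 21 (S)-3-hydroxy-1-(4-hydroxy-3,5-dimethoxyphenyl)-2-[4-(3-hydroxypropyl)-2-methoxyphenoxy]propan-1-one
Conditions: H2 (1 atm), 10% Pd/C, EtOAc, rt, stopped at full conversion; filtration through Celite
Reagents that add atoms: none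
Why: Hydrogenolysis of an aryl benzyl ether is much faster than reduction of the electron‑rich, conjugated aryl ketone, and the neutral conditions leave C2 intact.

## Compound list

1 | eugenol (4-allyl-2-methoxyphenol) | C=CCc1ccc(O)c(OC)c1 | starting material
2 | ethyl bromoacetate | CCOC(=O)CBr | starting material
3 | ethyl 2-(4-allyl-2-methoxyphenoxy)acetate | CCOC(=O)COc1ccc(CC=C)cc1OC | intermediate
4 | B‑alkyl‑9‑BBN adduct of 3 (formed in the flask) | CCOC(=O)COc1ccc(CCCB2C3CCCC2CCC3)cc1OC | intermediate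
5 | ethyl 2-[4-(3-hydroxypropyl)-2-methoxyphenoxy]acetate | CCOC(=O)COc1ccc(CCCO)cc1OC | intermediate
6 | ethyl 2-[4-(3-(TBSO)propyl)-2-methoxyphenoxy]acetate | CCOC(=O)COc1ccc(CCCO[Si](C)(C)C(C)(C)C)cc1OC | intermediate
7 | lithium 2-[4-(3-(TBSO)propyl)-2-methoxyphenoxy]acetate (formed in the flask) | [Li+].[O-]C(=O)COc1ccc(CCCO[Si](C)(C)C(C)(C)C)cc1OC | intermediate
8 | 2-[4-(3-(TBSO)propyl)-2-methoxyphenoxy]acetic acid | OC(=O)COc1ccc(CCCO[Si](C)(C)C(C)(C)C)cc1OC | intermediate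
9 | (R)-4-benzyl-1,3-oxazolidin-2-one | O=C1N[C@H](Cc2ccccc2)CO1 | starting material
10 | mixed pivalic anhydride of 8 (formed in the flask) | CC(C)(C)C(=O)OC(=O)COc1ccc(CCCO[Si](C)(C)C(C)(C)C)cc1OC | intermediate
11 | (R)-4-benzyl-3-{2-[4-(3-(TBSO)propyl)-2-methoxyphenoxy]acetyl}-1,3-oxazolidin-2-one | O=C(COc1ccc(CCCO[Si](C)(C)C(C)(C)C)cc1OC)N1[C@H](Cc2ccccc2)COC1=O | intermediate
12 | syringaldehyde (4-hydroxy-3,5-dimethoxybenzaldehyde) | COc1cc(C=O)cc(OC)c1O | starting material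
13 | 4-(benzyloxy)-3,5-dimethoxybenzaldehyde | COc1cc(C=O)cc(OC)c1OCc1ccccc1 | intermediate
14 | (Z)‑dibutylboron enolate of 11 (formed in the flask) | CCCCB(CCCC)O/C(=C\Oc1ccc(CCCO[Si](C)(C)C(C)(C)C)cc1OC)N1[C@H](Cc2ccccc2)COC1=O | intermediate
15 | dibutylboron aldolate of 16 (formed in the flask; 2R,3S) | O=C([C@H](Oc1ccc(CCCO[Si](C)(C)C(C)(C)C)cc1OC)[C@@H](OB(CCCC)CCCC)c1cc(OC)c(OCc2ccccc2)c(OC)c1)N1[C@H](Cc2ccccc2)COC1=O | intermediate
16 | (R)-4-benzyl-3-[(2R,3S)-3-[4-(benzyloxy)-3,5-dimethoxyphenyl]-3-hydroxy-2-[4-(3-(TBSO)propyl)-2-methoxyphenoxy]propanoyl]-1,3-oxazolidin-2-one | O=C([C@H](Oc1ccc(CCCO[Si](C)(C)C(C)(C)C)cc1OC)[C@@H](O)c1cc(OC)c(OCc2ccccc2)c(OC)c1)N1[C@H](Cc2ccccc2)COC1=O | intermediate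
17 | (1S,2S)-1-[4-(benzyloxy)-3,5-dimethoxyphenyl]-2-[4-(3-(TBSO)propyl)-2-methoxyphenoxy]propane-1,3-diol | OC[C@H](Oc1ccc(CCCO[Si](C)(C)C(C)(C)C)cc1OC)[C@@H](O)c1cc(OC)c(OCc2ccccc2)c(OC)c1 | intermediate
18 | (1S,2S)-1-[4-(benzyloxy)-3,5-dimethoxyphenyl]-3-(TBSO)-2-[4-(3-(TBSO)propyl)-2-methoxyphenoxy]propan-1-ol | CC(C)(C)[Si](C)(C)OC[C@H](Oc1ccc(CCCO[Si](C)(C)C(C)(C)C)cc1OC)[C@@H](O)c1cc(OC)c(OCc2ccccc2)c(OC)c1 | intermediate
19 | (S)-1-[4-(benzyloxy)-3,5-dimethoxyphenyl]-3-(TBSO)-2-[4-(3-(TBSO)propyl)-2-methoxyphenoxy]propan-1-one | CC(C)(C)[Si](C)(C)OC[C@H](Oc1ccc(CCCO[Si](C)(C)C(C)(C)C)cc1OC)C(=O)c1cc(OC)c(OCc2ccccc2)c(OC)c1 | intermediate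
20 | (S)-1-[4-(benzyloxy)-3,5-dimethoxyphenyl]-3-hydroxy-2-[4-(3-hydroxypropyl)-2-methoxyphenoxy]propan-1-one | OC[C@H](Oc1ccc(CCCO)cc1OC)C(=O)c1cc(OC)c(OCc2ccccc2)c(OC)c1 | intermediate
21 | (S)-3-hydroxy-1-(4-hydroxy-3,5-dimethoxyphenyl)-2-[4-(3-hydroxypropyl)-2-methoxyphenoxy]propan-1-one | COc1cc(CCCO)ccc1O[C@@H](CO)C(=O)c1cc(OC)c(O)c(OC)c1 | target

## Step count and risks

Total step count: 12. Longest linear sequence: 11 steps (1 to 21 through steps 1–5 and 7–12); step 6 is the one‑step side branch.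

Most likely to fail:

Step 7, the aldol. The electron‑rich aldehyde may add sluggishly, or facial selectivity may erode. The fallback changes auxiliary and metal and sets out from acid 8. EDC·HCl/DMAP coupling with purchased (R)-4-benzyl-1,3-thiazolidine-2-thione in CH2Cl2 gives the N‑acyl thiazolidinethione F3. TiCl4 (1.05 equiv), iPr2NEt (1.1 equiv) and N‑methyl‑2‑pyrrolidinone (1 equiv) in CH2Cl2 at 0 °C convert it to the chlorotitanium enolate F4 (not isolated). F4 adds to the TiCl4‑activated aldehyde 13 in the Evans‑syn sense (non‑chelated chair) to give the titanium aldolate F5 (not isolated), and aqueous NH4Cl releases the syn adduct F6. NaBH4 in THF/EtOH cleaves the thione auxiliary and returns the route at diol 17.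

Step 12, hydrogenolysis beside the α‑aryloxy aryl ketone. The risks are over‑reduction of the ketone or C–O cleavage. The fallback removes the benzyl group before the ketone exists and sets out from alcohol 18. H2 and 10% Pd/C in EtOAc give the free phenol F7. DDQ (1.2 equiv) in 1,4‑dioxane at rt dehydrogenates the p‑hydroxybenzylic alcohol selectively to the p‑hydroxyaryl ketone F8. HF·pyridine in THF/pyridine then removes both silyl ethers and arrives at target 21.

Step 2, hydroboration–oxidation beside the activated ester. The risk is partial reduction or saponification of the aryloxyacetate. The fallback hydroborates before the ester is installed and sets out from eugenol 1. 9-BBN (2.2 equiv, THF) first silences the phenol with loss of H2 and then adds to the alkene, giving the O‑boryl alkylborane F1 (not isolated). Aqueous NaOAc/H2O2 converts F1 to dihydroconiferyl alcohol F2. K2CO3 in acetone then alkylates only the phenol of F2 with 2 and returns the route at hydroxy ester 5.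

## Further compounds

F1 | step 2 | 9-{3-[4-(9-borabicyclo[3.3.1]nonan-9-yloxy)-3-methoxyphenyl]propyl}-9-borabicyclo[3.3.1]nonane | COc1cc(CCCB2C3CCCC2CCC3)ccc1OB1C2CCCC1CCC2
F2 | step 2 | dihydroconiferyl alcohol (4-(3-hydroxypropyl)-2-methoxyphenol) | COc1cc(CCCO)ccc1O
F3 | step 7 | 1-[(R)-4-benzyl-2-thioxo-1,3-thiazolidin-3-yl]-2-[4-(3-(TBSO)propyl)-2-methoxyphenoxy]ethan-1-one | O=C(COc1ccc(CCCO[Si](C)(C)C(C)(C)C)cc1OC)N1[C@H](Cc2ccccc2)CSC1=S
F4 | step 7 | (Z)‑trichlorotitanium enolate of F3 | Cl[Ti](Cl)(Cl)O/C(=C\Oc1ccc(CCCO[Si](C)(C)C(C)(C)C)cc1OC)N1[C@H](Cc2ccccc2)CSC1=S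
F5 | step 7 | trichlorotitanium aldolate of F6 (2R,3S) | O=C([C@H](Oc1ccc(CCCO[Si](C)(C)C(C)(C)C)cc1OC)[C@@H](O[Ti](Cl)(Cl)Cl)c1cc(OC)c(OCc2ccccc2)c(OC)c1)N1[C@H](Cc2ccccc2)CSC1=S
F6 | step 7 | (2R,3S)-3-[4-(benzyloxy)-3,5-dimethoxyphenyl]-1-[(R)-4-benzyl-2-thioxo-1,3-thiazolidin-3-yl]-3-hydroxy-2-[4-(3-(TBSO)propyl)-2-methoxyphenoxy]propan-1-one | O=C([C@H](Oc1ccc(CCCO[Si](C)(C)C(C)(C)C)cc1OC)[C@@H](O)c1cc(OC)c(OCc2ccccc2)c(OC)c1)N1[C@H](Cc2ccccc2)CSC1=S
F7 | step 12 | (1S,2S)-3-(TBSO)-1-(4-hydroxy-3,5-dimethoxyphenyl)-2-[4-(3-(TBSO)propyl)-2-methoxyphenoxy]propan-1-ol | CC(C)(C)[Si](C)(C)OC[C@H](Oc1ccc(CCCO[Si](C)(C)C(C)(C)C)cc1OC)[C@@H](O)c1cc(OC)c(O)c(OC)c1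
F8 | step 12 | (S)-3-(TBSO)-1-(4-hydroxy-3,5-dimethoxyphenyl)-2-[4-(3-(TBSO)propyl)-2-methoxyphenoxy]propan-1-one | CC(C)(C)[Si](C)(C)OC[C@H](Oc1ccc(CCCO[Si](C)(C)C(C)(C)C)cc1OC)C(=O)c1cc(OC)c(O)c(OC)c1
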